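The readings stem from a simulated flask for an exercise.

**Your hunch.** A charge of 0.25 M of starting complex, smaller than in either earlier run, led you to expect two incoming ligands per complex and so 100 % reacted. I would not have promised that.

| setting | Tuesday's | Sunday's | flask |
|---|---|---|---|
| starting complex | 0.35 M | 0.55 M | 0.25 M |
| incoming ligand | 0.50 M (fed, over 3.0 s) | 0.50 M (fed, over 3.0 s) | 0.500 M (fed, over 3.0 s) |
| remark | run made earlier; the fed solution adds 0.10 times the starting volume | run made earlier; the fed solution adds 0.10 times the starting volume | the fed solution adds 0.10 times the starting volume |
| time |  |  | 30 min |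

| run | time / min | starting complex / % | side product / % |
|---|---|---|---|
| Tuesday's | 2.00 | 40.4 | 14.1 |
| Tuesday's | 3.00 | 41.7 | 19.1 |
| Tuesday's | 4.00 | 40.2 | 22.4 |
| Tuesday's | 6.00 | 40.5 | 26.6 |
| Tuesday's | 10.0 | 40.0 | 30.2 |
| Tuesday's | 15.0 | 40.5 | 32.5 |
| Tuesday's | 25.0 | 39.3 | 35.5 |
| Sunday's | 1.33 | 53.5 | 9.0 |
| Sunday's | 4.00 | 56.5 | 17.4 |
| Sunday's | 6.00 | 57.6 | 18.8 |
| Sunday's | 10.0 | 58.0 | 22.1 |
| Sunday's | 15.0 | 58.0 | 25.1 |
| Sunday's | 20.0 | 58.6 | 25.9 |
| Sunday's | 25.0 | 58.6 | 27.1 |

(each reading ± 0.5 percentage points)

* the state of affairs at 30 min: stopped, and by what, or still going (forward and back rates have come level / all of the starting complex has reacted / the incoming ligand has run out first / it is still moving)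
* part of the starting complex gone at 30 min
* the side product standing at 30 min, as a percentage of the starting complex charged
* amount of complex with two exchanged if the flask were left three thousand times as long, in percent of the starting complex charged

- every charge counts on the volume at the start, and the solution that is fed holds the whole dose
- the reaction counts as stopped when no species that holds the starting complex changes by six tenths of a point or more over the second half of the time

**My count.** Tuesday's run levelled out with 39.3 % of its complex left at 25.0 min. The ligand itself was never read, so I took the whole charge as consumed. That last reading, with its scatter, made n = 2.35, the turnover count: ligand consumed per complex reacted. Sunday's last reading gave 2.20. Both stood above two, so on that assumption some complex took more than two ligands. I carried Tuesday's n, since its ligand per complex lay nearer the flask's than Sunday's did. With the ligand as limiting reagent, charge over n gave 85.0 % reacted once the whole charge was consumed.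

**The forecast.** It gave 80 % reacted, which is 5 percentage points below my figure, and 52 % of side product, “about two-thirds of the remaining 80%”. It put complex with two exchanged at 5 % in the long run, and its verdict on the state at the asked time was: it is still moving.

**The flask.** At 30 min the verdict was the same: it is still moving. It showed 79.0 % reacted and 42.0 % of side product, 10 points under the forecast, and 0 % of complex with two exchanged in the long run.

    complex with two exchanged + incoming ligand ⇌ leaving ligand + complex with three exchanged (K = 0.220, k = 0.0140 L mol⁻¹ s⁻¹)
    complex with one exchanged + incoming ligand ⇌ leaving ligand + complex with two exchanged (K = 0.820, k = 0.0580 L mol⁻¹ s⁻¹)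
    complex with three exchanged + incoming ligand ⇌ leaving ligand + complex with four exchanged (K = 0.660, k = 0.230 L mol⁻¹ s⁻¹)
    starting complex + incoming ligand ⇌ leaving ligand + complex with one exchanged (K = 1.50, k = 0.0890 L mol⁻¹ s⁻¹)
    complex with two exchanged + incoming ligand → over-reaction product (k = 0.150 L mol⁻¹ s⁻¹)
    leaving ligand + complex with two exchanged → side product (k = 0.120 L mol⁻¹ s⁻¹)

**Counting again.** With 5.7 % of the ligand still there at 30.0 min, the flask's own n came to 2.39, beside Tuesday's 2.35. At 0.271 min, complex with two exchanged in the flask went to side product at 0.24 of its rate to over-reaction product. At 30.0 min, the flask held 33.8 % of over-reaction product beside the side product. The neighbour charged with 0.62 M of starting complex had a ligand per complex nearer Sunday's than Tuesday's, so I used Sunday's n, which gives 36.7 % reacted with the whole charge taken as consumed; that flask showed 36.9 % at 30.0 min.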